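**Retrosynthetic overview**

1. The target is a spiro bis-lactone: ring A is the lactone that carries the decenyl chain, ring B the dihydroxy lactone that carries CO2H. The last step lets aqueous acid unfold a bridged bicyclic ortho ester into both lactones.
2. Key disconnection: the two C–C bonds of ring B that end at the atoms flanking its ring oxygen (lactone C=O carbon to CH(OH) carbon, and C(OH)(CO2H) carbon to spiro carbon). Both are made at once by [3+2] cycloaddition of a carbonyl ylide (spiro C–O–carboxyl C) with tert-butyl (E)-3-nitroacrylate.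
3. Enabling feature: in ring B the ring oxygen lies between the spiro carbon and a carboxyl-level carbon, and the ring-A oxygen is 1,3 to the spiro carbon. A methyl carbonate on the ring-A oxygen can therefore deliver its carbonyl oxygen to a carbene at the spiro carbon through a six-membered ring. This temporary 1,3-dioxane ring stands in for ring A and relays the carbinol configuration to the spiro centre.
4. After the key step, the nitro group becomes the ketone that is reduced to the CH(OH) of ring B, and the tertiary OH is added by enolate hydroxylation, both on the exo face of the bicycle.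
5. Ring order: dioxane ring and carbon skeleton of ring B (step 7), then ring B lactone and ring A lactone (step 11). The diazo carbonate comes from (R)-epichlorohydrin, 9-bromonon-1-ene and 1,3-dithiane.

Key step: step 7

Remark: (R)-epichlorohydrin, 9-bromonon-1-ene, 1,3-dithiane and tert-butyl acrylate are taken as commercial; locants C1 to C8 below are those of the 2,8-dioxabicyclo[3.2.1]octane intermediates (C1 ortho ester carbon, C3 carbinol carbon, C5 future spiro carbon, C6 and C7 the carbons from the nitroacrylate).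

**Route**

Step 1
Reactants: 1 9-bromonon-1-ene; 2 (R)-2-(chloromethyl)oxirane
Product: 5 (2R)-2-(dec-9-en-1-yl)oxirane, via non-8-en-1-ylmagnesium bromide 3 (not isolated), via (2R)-1-chlorododec-11-en-2-ol 4 (not isolated)
Conditions: Mg, THF, 40 °C; then 2, CuI (5 mol %), THF, −40 → −20 °C; then aq. NaOH, rt
Reagents that add atoms: none
Why: Copper-catalysed Grignard opening of the oxirane of 2 at its CH2 terminus and base-induced Williamson closure of the chlorohydrin 4 should give 5 with the R configuration of 2 unchanged, since no bond to the stereocentre is broken.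

Step 2
Reactants: 5 (2R)-2-(dec-9-en-1-yl)oxirane; 6 1,3-dithiane
Product: 8 (2R)-1-(1,3-dithian-2-yl)dodec-11-en-2-ol, via 2-lithio-1,3-dithiane 7 (not isolated)
Conditions: 6, n-BuLi, THF, −30 °C; then 5, −30 → 0 °C; H2O
Reagents that add atoms: none
Why: SN2 opening of the terminal epoxide at its CH2 carbon by the lithiated dithiane (Corey–Seebach acyl anion equivalent) keeps the carbinol centre R and brings in the carbon that becomes the spiro carbon.

Step 3
Reactants: 8 (2R)-1-(1,3-dithian-2-yl)dodec-11-en-2-ol
Product: 10 methyl 2-[(2R)-2-[(methoxycarbonyl)oxy]dodec-11-en-1-yl]-1,3-dithiane-2-carboxylate, via dilithium salt 9 (not isolated)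
Conditions: n-BuLi (2.3 equiv), THF, −30 °C; then transfer into ClCO2Me (4 equiv), THF, −78 °C
Reagents that add atoms: methyl chloroformate, COC(=O)Cl
Why: The dianion 9 (lithium alkoxide plus 2-lithiodithiane) is acylated on oxygen and on carbon by methyl chloroformate, both standard acylations, and the inverse cold addition into excess reagent is meant to outrun intramolecular attack of the carbanion on the new carbonate.

Step 4
Reactants: 10 methyl 2-[(2R)-2-[(methoxycarbonyl)oxy]dodec-11-en-1-yl]-1,3-dithiane-2-carboxylate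
Product: 11 methyl (4R)-4-[(methoxycarbonyl)oxy]-2-oxotetradec-13-enoate
Conditions: PhI(OCOCF3)2, MeCN–H2O (9:1), 0 °C
Reagents that add atoms: water, O
Why: Oxidative dethioacetalisation with the hypervalent iodine reagent in wet acetonitrile unmasks the 2-oxo ester under non-basic conditions that the terminal alkene and the base-labile beta-carbonate tolerate.

Step 5
Reactants: 11 methyl (4R)-4-[(methoxycarbonyl)oxy]-2-oxotetradec-13-enoate
Product: 13 methyl (4R)-2-diazo-4-[(methoxycarbonyl)oxy]tetradec-13-enoate, via tosylhydrazone 12 (not isolated)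
Conditions: TsNHNH2, MeOH, rt; then DBU, CH2Cl2, 0 °C
Reagents that add atoms: p-toluenesulfonyl hydrazide, Cc1ccc(cc1)S(=O)(=O)NN
Why: Condensation of the activated ketone with tosylhydrazide and base-induced loss of p-toluenesulfinate from the hydrazone (Bamford–Stevens type synthesis of an alpha-diazo ester) installs the diazo group without ester enolate chemistry, which would cyclise onto the gamma-carbonate.

Step 6
Reactants: 14 tert-butyl prop-2-enoate
Product: 16 tert-butyl (E)-3-nitroprop-2-enoate, via tert-butyl 2-iodo-3-nitropropanoate 15 (not isolated)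
Conditions: N2O4, I2, Et2O, 0 °C; then NaOAc, Et2O, rt
Reagents that add atoms: dinitrogen tetroxide, O=[N+]([O-])[N+](=O)[O-]
Why: Iodonitration of the acrylate (NO2 adds to the CH2 terminus, iodine to the alpha carbon) followed by acetate-induced E2 loss of HI is the established route to (E)-3-nitroacrylates.

Step 7
Reactants: 13 methyl (4R)-2-diazo-4-[(methoxycarbonyl)oxy]tetradec-13-enoate; 16 tert-butyl (E)-3-nitroprop-2-enoate
Product: 19 6-tert-butyl 5-methyl (1R,3R,5S)-3-(dec-9-en-1-yl)-1-methoxy-7-nitro-2,8-dioxabicyclo[3.2.1]octane-5,6-dicarboxylate, via rhodium carbene 17 (not isolated), via carbonyl ylide 18 (not isolated)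
Conditions: Rh2(O2CCMe3)4 (2 mol %), 16 (3 equiv), CH2Cl2, −40 °C, slow addition of 13; then −40 → 0 °C
Reagents that add atoms: none
Why: Proposed new method: loss of N2 from 13 at Rh2(O2CCMe3)4 should give carbene 17, its electrophilic carbon is captured by the carbonyl oxygen of the carbonate through a six-membered ring (carbene C, CH2, CH, O, carbonate C, carbonyl O) to give the alkoxy-stabilised carbonyl ylide 18, and 18 adds across the C=C of 16 in a suprafacial [3+2] cycloaddition that closes the five-membered ring (spiro C, O, carbonate C and both alkene carbons) and forms the bond from the carbonate carbon to the nitro-bearing carbon together with the bond from the ester-bearing alkene carbon to the former carbene carbon. The closest known reaction type is the rhodium-catalysed tandem formation of six-membered carbonyl ylides from alpha-diazo esters and ester carbonyl groups with intermolecular cycloaddition to electron-poor alkenes or alkynes, which gives the same dioxabicyclooctane skeleton, and the untested element is the use of a carbonate carbonyl, which makes the bridgehead an ortho ester and so delivers the future lactone carbon of ring B at its final oxidation level. The ylide is an ester enolate tied to a trialkoxycarbenium ion, so its nucleophilic carbene-derived carbon should attack the alkene carbon beta to the nitro group (the ester-bearing carbon, the established site of nucleophilic attack on 3-nitroacrylates) and the nitronate carbon then bonds to the cationic carbonate carbon, which fixes the regiochemistry. The existing carbinol centre places the decenyl chain equatorial on the developing chair of the dioxane ring and the alkene adds to the ylide face that carries the carbinol hydrogen, which sets both bridgeheads together (1R,5S, C5 being the future spiro centre), whereas the trans-related centres C6 and C7 may form as either pair because they are reset in steps 8 to 10. The selectivities needed are carbonyl capture of the carbene ahead of its 1,2-hydride shift, secured by the six-membered intramolecular capture, the bulky pivalate ligands and the low temperature, and cycloaddition ahead of direct pyrazoline formation between 13 and 16, secured by slow addition of 13 to catalyst and excess 16.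

Step 8
Reactants: 19 6-tert-butyl 5-methyl (1R,3R,5S)-3-(dec-9-en-1-yl)-1-methoxy-7-nitro-2,8-dioxabicyclo[3.2.1]octane-5,6-dicarboxylate
Product: 21 6-tert-butyl 5-methyl (1R,3R,5S)-3-(dec-9-en-1-yl)-1-methoxy-7-oxo-2,8-dioxabicyclo[3.2.1]octane-5,6-dicarboxylate, via potassium nitronate 20 (not isolated)
Conditions: KOH (1.05 equiv), MeOH, −20 °C; then KHSO5 (as 2KHSO5·KHSO4·K2SO4), Na2HPO4, H2O–MeOH, 0 °C
Reagents that add atoms: potassium peroxymonosulfate, [K+].[O-]S(=O)(=O)OO
Why: Oxidative Nef reaction, in which the nitronate 20 is oxidised at carbon by peroxymonosulfate and loses nitrite, turns both C6/C7 isomers of 19 into one enolisable beta-keto ester without touching the three fixed stereocentres.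

Step 9
Reactants: 21 6-tert-butyl 5-methyl (1R,3R,5S)-3-(dec-9-en-1-yl)-1-methoxy-7-oxo-2,8-dioxabicyclo[3.2.1]octane-5,6-dicarboxylate
Product: 23 6-tert-butyl 5-methyl (1R,3R,5S,6S)-3-(dec-9-en-1-yl)-6-hydroxy-1-methoxy-7-oxo-2,8-dioxabicyclo[3.2.1]octane-5,6-dicarboxylate, via potassium enolate 22 (not isolated)
Conditions: KN(SiMe3)2, THF, −78 °C; then 2-(phenylsulfonyl)-3-phenyloxaziridine, −78 °C; aq. NH4Cl
Reagents that add atoms: 2-(phenylsulfonyl)-3-phenyloxaziridine, O=S(=O)(c1ccccc1)N1OC1c1ccccc1
Why: Davis hydroxylation of the beta-keto ester enolate 22 by the N-sulfonyloxaziridine should occur on the exo face of the bicycle, the endo face being covered by the three-atom O–CH–CH2 bridge, so that the new tertiary OH is exo and the tert-butyl ester endo (6S).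

Step 10
Reactants: 23 6-tert-butyl 5-methyl (1R,3R,5S,6S)-3-(dec-9-en-1-yl)-6-hydroxy-1-methoxy-7-oxo-2,8-dioxabicyclo[3.2.1]octane-5,6-dicarboxylate
Product: 24 6-tert-butyl 5-methyl (1R,3R,5S,6R,7R)-3-(dec-9-en-1-yl)-6,7-dihydroxy-1-methoxy-2,8-dioxabicyclo[3.2.1]octane-5,6-dicarboxylate
Conditions: NaBH4, MeOH–THF, −40 °C
Reagents that add atoms: none
Why: Borohydride reduction of the bridged ketone from its open exo face, the usual course for ketones on the two-carbon bridge of such bicycles, should give the endo alcohol (7R) and with it the trans diol of ring B.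

Step 11
Reactants: 24 6-tert-butyl 5-methyl (1R,3R,5S,6R,7R)-3-(dec-9-en-1-yl)-6,7-dihydroxy-1-methoxy-2,8-dioxabicyclo[3.2.1]octane-5,6-dicarboxylate
Product: 25 (3R,4R,5S,8R)-8-(dec-9-en-1-yl)-3,4-dihydroxy-2,6-dioxo-1,7-dioxaspiro[4.4]nonane-4-carboxylic acid
Conditions: CF3CO2H–H2O (9:1), 0 °C → rt; then toluene, 50 °C
Reagents that add atoms: water, O
Why: Aqueous acid hydrolyses the ortho ester to the lactone on the tertiary bridging oxygen (ring B), lets the freed secondary OH transesterify the neighbouring methyl ester (ring A, releasing methanol) and cleaves the tert-butyl ester by acidolysis, none of which touches the four stereocentres.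

**Compound list**

1 | 9-bromonon-1-ene | C=CCCCCCCCBr | starting material
2 | (R)-2-(chloromethyl)oxirane ((R)-epichlorohydrin) | ClC[C@H]1CO1 | starting material
3 | non-8-en-1-ylmagnesium bromide | C=CCCCCCCC[Mg]Br | intermediate
4 | (2R)-1-chlorododec-11-en-2-ol | C=CCCCCCCCC[C@@H](O)CCl | intermediate
5 | (2R)-2-(dec-9-en-1-yl)oxirane | C=CCCCCCCCC[C@@H]1CO1 | intermediate
6 | 1,3-dithiane | C1CSCSC1 | starting material
7 | 2-lithio-1,3-dithiane | [Li]C1SCCCS1 | intermediate
8 | (2R)-1-(1,3-dithian-2-yl)dodec-11-en-2-ol | C=CCCCCCCCC[C@@H](O)CC1SCCCS1 | intermediate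
9 | dilithium salt of 8 (lithium alkoxide and 2-lithiodithiane) | [Li+].[Li+].C=CCCCCCCCC[C@@H]([O-])C[C-]1SCCCS1 | intermediate
10 | methyl 2-[(2R)-2-[(methoxycarbonyl)oxy]dodec-11-en-1-yl]-1,3-dithiane-2-carboxylate | C=CCCCCCCCC[C@@H](OC(=O)OC)CC1(C(=O)OC)SCCCS1 | intermediate
11 | methyl (4R)-4-[(methoxycarbonyl)oxy]-2-oxotetradec-13-enoate | C=CCCCCCCCC[C@@H](OC(=O)OC)CC(=O)C(=O)OC | intermediate
12 | methyl (4R)-4-[(methoxycarbonyl)oxy]-2-(tosylhydrazinylidene)tetradec-13-enoate | C=CCCCCCCCC[C@@H](OC(=O)OC)CC(=NNS(=O)(=O)c1ccc(C)cc1)C(=O)OC | intermediate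
13 | methyl (4R)-2-diazo-4-[(methoxycarbonyl)oxy]tetradec-13-enoate | C=CCCCCCCCC[C@@H](OC(=O)OC)CC(=[N+]=[N-])C(=O)OC | intermediate
14 | tert-butyl prop-2-enoate (tert-butyl acrylate) | C=CC(=O)OC(C)(C)C | starting material
15 | tert-butyl 2-iodo-3-nitropropanoate (racemic) | O=C(OC(C)(C)C)C(I)C[N+](=O)[O-] | intermediate
16 | tert-butyl (E)-3-nitroprop-2-enoate | O=C(OC(C)(C)C)/C=C/[N+](=O)[O-] | intermediate
17 | rhodium carbene from 13 (carboxylate ligands on rhodium omitted) | C=CCCCCCCCC[C@@H](OC(=O)OC)CC(=[Rh])C(=O)OC | intermediate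
18 | (6R)-6-(dec-9-en-1-yl)-2-methoxy-4-(methoxycarbonyl)-5,6-dihydro-4H-1,3-dioxin-3-ium-4-ide (cyclic carbonyl ylide) | COC1=[O+][C-](C(=O)OC)C[C@@H](CCCCCCCCC=C)O1 | intermediate
19 | 6-tert-butyl 5-methyl (1R,3R,5S)-3-(dec-9-en-1-yl)-1-methoxy-7-nitro-2,8-dioxabicyclo[3.2.1]octane-5,6-dicarboxylate (decenyl exo; C6 and C7 trans, either trans pair) | CO[C@]12O[C@H](CCCCCCCCC=C)C[C@](C(=O)OC)(O1)C(C(=O)OC(C)(C)C)C2[N+](=O)[O-] | intermediate
20 | potassium nitronate of 19 | CO[C@]12O[C@H](CCCCCCCCC=C)C[C@](C(=O)OC)(O1)C(C(=O)OC(C)(C)C)C2=[N+]([O-])[O-].[K+] | intermediate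
21 | 6-tert-butyl 5-methyl (1R,3R,5S)-3-(dec-9-en-1-yl)-1-methoxy-7-oxo-2,8-dioxabicyclo[3.2.1]octane-5,6-dicarboxylate (C6 enolisable) | CO[C@]12O[C@H](CCCCCCCCC=C)C[C@](C(=O)OC)(O1)C(C(=O)OC(C)(C)C)C2=O | intermediate
22 | potassium enolate of 21 | CO[C@]12O[C@H](CCCCCCCCC=C)C[C@](C(=O)OC)(O1)C(C(=O)OC(C)(C)C)=C2[O-].[K+] | intermediate
23 | 6-tert-butyl 5-methyl (1R,3R,5S,6S)-3-(dec-9-en-1-yl)-6-hydroxy-1-methoxy-7-oxo-2,8-dioxabicyclo[3.2.1]octane-5,6-dicarboxylate (6-OH exo) | CO[C@]12O[C@H](CCCCCCCCC=C)C[C@](C(=O)OC)(O1)[C@@](O)(C(=O)OC(C)(C)C)C2=O | intermediate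
24 | 6-tert-butyl 5-methyl (1R,3R,5S,6R,7R)-3-(dec-9-en-1-yl)-6,7-dihydroxy-1-methoxy-2,8-dioxabicyclo[3.2.1]octane-5,6-dicarboxylate (6-OH exo, 7-OH endo) | CO[C@]12O[C@H](CCCCCCCCC=C)C[C@](C(=O)OC)(O1)[C@@](O)(C(=O)OC(C)(C)C)[C@H]2O | intermediate
25 | (3R,4R,5S,8R)-8-(dec-9-en-1-yl)-3,4-dihydroxy-2,6-dioxo-1,7-dioxaspiro[4.4]nonane-4-carboxylic acid | C=CCCCCCCCC[C@@H]1C[C@@]2(OC(=O)[C@H](O)[C@]2(O)C(=O)O)C(=O)O1 | target

**Step count and risks**

Total steps: 11. Longest linear sequence: 10 steps (steps 1 to 5 and 7 to 11).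

Most likely to fail:

1. Step 7 (the step proposed as new). The carbene may undergo 1,2-hydride shift to the alk-2-enoate before the carbonate oxygen captures it, or the ylide may lose or shift its O-methyl group before it meets the nitroacrylate. The fallback uses known chemistry, sets out from 11 and comes back to the route at 25. Aldol addition of the lithium enolate of di-tert-butyl (4R,5R)-2,2-dimethyl-1,3-dioxolane-4,5-dicarboxylate (LiN(iPr)2, THF, −78 °C) to the ketone of 11 should give di-tert-butyl (4R,5R)-4-[(2S,4R)-2-hydroxy-1-methoxy-4-[(methoxycarbonyl)oxy]-1-oxotetradec-13-en-2-yl]-2,2-dimethyl-1,3-dioxolane-4,5-dicarboxylate F1, the ketone entering anti to the neighbouring ester of the tartrate enolate. K2CO3 in methanol at 0 °C then removes the methyl carbonate and the freed alkoxide closes ring A to give di-tert-butyl (4R,5R)-4-[(3S,5R)-5-(dec-9-en-1-yl)-3-hydroxy-2-oxooxolan-3-yl]-2,2-dimethyl-1,3-dioxolane-4,5-dicarboxylate F2. CF3CO2H–H2O removes the acetonide and both tert-butyl esters and closes ring B onto the tertiary OH to give 25.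

2. Step 8. The nitronate may expel an ortho ester oxygen (ring-opening beta-elimination), or the substrate may lose HNO2 by deprotonation at C6, before oxidation takes place. The fallback sets out from 19 and comes back at 21. SmI2 (THF–MeOH, −78 °C) reduces the nitro group by electron transfer without a carbanion next to the ortho ester and should give 6-tert-butyl 5-methyl (1R,3R,5S)-3-(dec-9-en-1-yl)-7-(hydroxyamino)-1-methoxy-2,8-dioxabicyclo[3.2.1]octane-5,6-dicarboxylate F3. MnO2 (CH2Cl2) dehydrogenates it to 6-tert-butyl 5-methyl (1R,3R,5S)-3-(dec-9-en-1-yl)-7-(hydroxyimino)-1-methoxy-2,8-dioxabicyclo[3.2.1]octane-5,6-dicarboxylate F4. Oxime exchange with glyoxylic acid (aq. THF, NaOAc) then gives ketone 21.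

3. Step 5. Under the base, the keto ester or its hydrazone may lose the beta-carbonate by E1cB elimination instead of losing sulfinate. The fallback sets out from 11 and comes back at 13. Hydrazine hydrate (MeOH, AcOH, 0 °C) should give methyl (4R)-2-hydrazinylidene-4-[(methoxycarbonyl)oxy]tetradec-13-enoate F5, which MnO2 (CH2Cl2, 0 °C) dehydrogenates to 13 under neutral conditions.

**Further compounds**

F1 | step 7 | di-tert-butyl (4R,5R)-4-[(2S,4R)-2-hydroxy-1-methoxy-4-[(methoxycarbonyl)oxy]-1-oxotetradec-13-en-2-yl]-2,2-dimethyl-1,3-dioxolane-4,5-dicarboxylate | C=CCCCCCCCC[C@@H](OC(=O)OC)C[C@@](O)(C(=O)OC)[C@]1(C(=O)OC(C)(C)C)OC(C)(C)O[C@H]1C(=O)OC(C)(C)C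
F2 | step 7 | di-tert-butyl (4R,5R)-4-[(3S,5R)-5-(dec-9-en-1-yl)-3-hydroxy-2-oxooxolan-3-yl]-2,2-dimethyl-1,3-dioxolane-4,5-dicarboxylate | C=CCCCCCCCC[C@@H]1C[C@](O)([C@]2(C(=O)OC(C)(C)C)OC(C)(C)O[C@H]2C(=O)OC(C)(C)C)C(=O)O1
F3 | step 8 | 6-tert-butyl 5-methyl (1R,3R,5S)-3-(dec-9-en-1-yl)-7-(hydroxyamino)-1-methoxy-2,8-dioxabicyclo[3.2.1]octane-5,6-dicarboxylate | CO[C@]12O[C@H](CCCCCCCCC=C)C[C@](C(=O)OC)(O1)C(C(=O)OC(C)(C)C)C2NO
F4 | step 8 | 6-tert-butyl 5-methyl (1R,3R,5S)-3-(dec-9-en-1-yl)-7-(hydroxyimino)-1-methoxy-2,8-dioxabicyclo[3.2.1]octane-5,6-dicarboxylate | CO[C@]12O[C@H](CCCCCCCCC=C)C[C@](C(=O)OC)(O1)C(C(=O)OC(C)(C)C)C2=NO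
F5 | step 5 | methyl (4R)-2-hydrazinylidene-4-[(methoxycarbonyl)oxy]tetradec-13-enoate | C=CCCCCCCCC[C@@H](OC(=O)OC)CC(=NN)C(=O)OC
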